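## Retrosynthetic overview

1. The last C–C bond made is acyl carbon to pyridine C3: a 3-lithio-2,4-dialkoxy-5-arylpyridine (fragment B) adds to the Weinreb amide of the decalin dienoic acid (fragment A). Fluoride-labile O-protection (two 2-(trimethylsilyl)ethyl ethers, one triisopropylsilyl ether) is removed last.
2. Fragment A: the C1 propenyl group comes from a Suzuki coupling of a dienyl triflate. The triflate comes from a 2-carbamoyl enone, made by α-iodination and aminocarbonylation of a bicyclic enone.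
3. The trans-fused bicyclic enone comes from an acyclic keto enal in one amine-mediated cascade. An intramolecular Michael addition closes ring B first (C4a–C8a bond), then an intramolecular aldol condensation closes ring A (C2–C3 bond).
4. The keto enal comes from (S)-citronellyl bromide (source of the C7 stereocentre), N-methoxy-N-methylacetamide and methacrolein.
5. Fragment B comes from 5-bromo-2,4-dichloropyridine and 4-bromophenol (SNAr, Suzuki coupling, C3 bromination).

Assumption: (S)-(+)-citronellyl bromide is bought as the chiral-pool starting material. Decalin atoms are numbered as in the target (C1 propenyl, C2 acyl, C4 and C7 methyl, C4a/C8a ring fusion). The target is (4aS,7S,8aS), a trans-decalin with an equatorial C7 methyl.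

## Route

**Step 1**
Reactants: 1 (S)-citronellyl bromide [(S)-8-bromo-2,6-dimethyloct-2-ene]; 2 N-methoxy-N-methylacetamide
Product: 4 (S)-5,9-dimethyldec-8-en-2-one, via citronellylmagnesium bromide 3 (not isolated)
Conditions: Mg, THF, reflux; then 2, 0 °C to rt; 1 M HCl
Reagents that add atoms: none
Why: Grignard acylation of a Weinreb amide stops at the methyl ketone because the chelated tetrahedral adduct survives until work-up, and the chiral-pool stereocentre (future C7) is not touched.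

**Step 2**
Reactants: 4 (S)-5,9-dimethyldec-8-en-2-one; 5 methacrolein
Product: 6 (2E,6S)-2,6-dimethyl-9-oxodec-2-enal
Conditions: 5 (8 equiv), second-generation Hoveyda–Grubbs catalyst RuCl2(H2IMes)(=CH-C6H4-2-Oi-Pr) (5 mol %), CH2Cl2, 40 °C
Reagents that add atoms: none
Why: Olefin cross-metathesis of the prenyl terminus with excess methacrolein gives the thermodynamically favoured (E)-2-methyl enal and volatile isobutene, while the ketone is inert.

**Step 3**
Reactants: 6 (2E,6S)-2,6-dimethyl-9-oxodec-2-enal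
Product: 8 (4aR,7S,8aS)-4,7-dimethyl-4a,5,6,7,8,8a-hexahydronaphthalen-1(4H)-one (C4 epimers), via keto aldehyde 7 (not isolated)
Conditions: pyrrolidine (0.3 equiv), AcOH (0.3 equiv), toluene (0.02 M), rt, 24 h; then 70 °C
Reagents that add atoms: none
Why: An enamine/iminium-mediated intramolecular Michael addition (6-exo-trig, chair-like transition state with the methyl group equatorial) sets C4a trans-1,4 to C7, the epimerisable C8a settles diequatorial (trans ring fusion), and the only possible six-membered intramolecular aldol condensation then closes ring A; the C4 epimers do not matter because C4 becomes sp2 in step 6.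

**Step 4**
Reactants: 8 (4aR,7S,8aS)-4,7-dimethyl-4a,5,6,7,8,8a-hexahydronaphthalen-1(4H)-one
Product: 9 (4aR,7S,8aS)-2-iodo-4,7-dimethyl-4a,5,6,7,8,8a-hexahydronaphthalen-1(4H)-one
Conditions: I2, pyridine, CH2Cl2, 0 °C to rt
Reagents that add atoms: iodine, II
Why: Johnson α-iodination of an enone (pyridine conjugate addition, iodination of the enolate, elimination) places the halogen on C2 only.

**Step 5**
Reactants: 9 (4aR,7S,8aS)-2-iodo-4,7-dimethyl-4a,5,6,7,8,8a-hexahydronaphthalen-1(4H)-one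
Product: 10 (4aR,7S,8aS)-N-methoxy-N,4,7-trimethyl-1-oxo-1,4,4a,5,6,7,8,8a-octahydronaphthalene-2-carboxamide
Conditions: CO (1 atm), MeNH(OMe)·HCl, Pd(OAc)2 (5 mol %), PPh3, Et3N, DMF, 55 °C
Reagents that add atoms: carbon monoxide, [C-]#[O+]; N,O-dimethylhydroxylamine hydrochloride, CNOC.Cl
Why: Palladium-catalysed aminocarbonylation of the vinyl iodide (oxidative addition, CO insertion, aminolysis of the acylpalladium) installs the future ketone carbon directly as a Weinreb amide.

**Step 6**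
Reactants: 10 (4aR,7S,8aS)-N-methoxy-N,4,7-trimethyl-1-oxo-1,4,4a,5,6,7,8,8a-octahydronaphthalene-2-carboxamide
Product: 12 (4aS,7S,8aS)-2-[methoxy(methyl)carbamoyl]-4,7-dimethyl-4a,5,6,7,8,8a-hexahydronaphthalen-1-yl trifluoromethanesulfonate, via sodium dienolate 11 (not isolated)
Conditions: NaH, THF, 0 °C to rt; then PhNTf2, rt
Reagents that add atoms: N-phenylbis(trifluoromethanesulfonimide), O=S(=O)(N(c1ccccc1)S(=O)(=O)C(F)(F)F)C(F)(F)F
Why: γ-Deprotonation at C4 gives the doubly stabilised dienolate, the only enolate formed under equilibrating conditions, and O-sulfonylation (enol triflate formation) fixes the C1=C2/C3=C4 diene and erases the C4 stereocentre.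

**Step 7**
Reactants: 12 the dienyl triflate; 13 (E)-prop-1-en-1-ylboronic acid
Product: 14 (4aS,7S,8aS)-N-methoxy-N,4,7-trimethyl-1-[(E)-prop-1-en-1-yl]-4a,5,6,7,8,8a-hexahydronaphthalene-2-carboxamide
Conditions: Pd(PPh3)4 (5 mol %), K3PO4, 1,4-dioxane/H2O, 60 °C
Reagents that add atoms: none
Why: Suzuki–Miyaura coupling of the electron-poor β-carbamoyl dienyl triflate with an (E)-alkenylboronic acid proceeds with retention of the alkene geometry.

**Step 8**
Reactants: 15 4-bromophenol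
Product: 16 (4-bromophenoxy)triisopropylsilane
Conditions: i-Pr3SiCl, imidazole, DMF, rt
Reagents that add atoms: chlorotriisopropylsilane, CC(C)[Si](Cl)(C(C)C)C(C)C
Why: Silyl ether formation gives a bulky phenol protecting group that tolerates butyllithium, aqueous carbonate and NBS and is cleaved by fluoride in the last step.

**Step 9**
Reactants: 16 (4-bromophenoxy)triisopropylsilane
Product: 19 [4-(triisopropylsilyloxy)phenyl]boronic acid, via aryllithium 17 (not isolated), via lithium triisopropoxy(aryl)borate 18 (not isolated)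
Conditions: n-BuLi, THF, −78 °C; B(Oi-Pr)3, −78 °C to rt; 1 M HCl, 0 °C
Reagents that add atoms: triisopropyl borate, CC(C)OB(OC(C)C)OC(C)C; water, O
Why: Bromine–lithium exchange, borylation of the aryllithium by a trialkyl borate and hydrolysis is the standard boronic acid synthesis.

**Step 10**
Reactants: 20 5-bromo-2,4-dichloropyridine
Product: 22 5-bromo-2,4-bis[2-(trimethylsilyl)ethoxy]pyridine, via monoether 21 (not isolated)
Conditions: Me3SiCH2CH2OH (2.6 equiv), NaH (2.6 equiv), THF, 0 °C then reflux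
Reagents that add atoms: 2-(trimethylsilyl)ethanol, C[Si](C)(C)CCO
Why: Double nucleophilic aromatic substitution (SNAr) occurs at the 4- and 2-positions activated by the ring nitrogen, while the unactivated 5-bromide stays.

**Step 11**
Reactants: 22 5-bromo-2,4-bis[2-(trimethylsilyl)ethoxy]pyridine; 19 [4-(triisopropylsilyloxy)phenyl]boronic acid
Product: 23 2,4-bis[2-(trimethylsilyl)ethoxy]-5-[4-(triisopropylsilyloxy)phenyl]pyridine
Conditions: PdCl2(dppf) (5 mol %), Na2CO3, 1,2-dimethoxyethane/H2O, 80 °C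
Reagents that add atoms: none
Why: Suzuki–Miyaura coupling at the only carbon–bromine bond builds the 5-arylpyridine.

**Step 12**
Reactants: 23 2,4-bis[2-(trimethylsilyl)ethoxy]-5-[4-(triisopropylsilyloxy)phenyl]pyridine
Product: 24 3-bromo-2,4-bis[2-(trimethylsilyl)ethoxy]-5-[4-(triisopropylsilyloxy)phenyl]pyridine
Conditions: NBS (1.05 equiv), MeCN, 0 °C to rt, dark
Reagents that add atoms: N-bromosuccinimide, O=C1CCC(=O)N1Br
Why: Electrophilic aromatic bromination goes to C3, which is ortho to both alkoxy groups and the only open activated pyridine position, while the aryl ring is shielded by the bulky silyl ether.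

**Step 13**
Reactants: 24 the 3-bromopyridine; 14 the dienyl Weinreb amide
Product: 26 [(4aS,7S,8aS)-4,7-dimethyl-1-[(E)-prop-1-en-1-yl]-4a,5,6,7,8,8a-hexahydronaphthalen-2-yl]{2,4-bis[2-(trimethylsilyl)ethoxy]-5-[4-(triisopropylsilyloxy)phenyl]pyridin-3-yl}methanone, via pyridyllithium 25 (not isolated)
Conditions: 24 (1.3 equiv), n-BuLi, THF, −78 °C, 15 min; then 14, −78 to −20 °C; H2O
Reagents that add atoms: none
Why: Bromine–lithium exchange gives a regiodefined 3-lithiopyridine that adds once to the Weinreb amide (Weinreb ketone synthesis, chelated tetrahedral intermediate), so there is no over-addition and no stereocentre is touched.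

**Step 14**
Reactants: 26 the protected ketone
Product: 27 ilicicolin J, 3-{[(4aS,7S,8aS)-4,7-dimethyl-1-[(E)-prop-1-en-1-yl]-4a,5,6,7,8,8a-hexahydronaphthalen-2-yl]carbonyl}-4-hydroxy-5-(4-hydroxyphenyl)pyridin-2(1H)-one
Conditions: Bu4NF (6 equiv), THF, 0 to 40 °C; AcOH quench
Reagents that add atoms: none
Why: Fluoride-induced fragmentation of both 2-(trimethylsilyl)ethyl ethers and desilylation of the aryl silyl ether unveil the 4-hydroxy-2-pyridone and the phenol without acid or reduction that would endanger the triene ketone.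

## Compound list

1 | (S)-citronellyl bromide, (S)-8-bromo-2,6-dimethyloct-2-ene | BrCC[C@@H](C)CCC=C(C)C | starting material
2 | N-methoxy-N-methylacetamide | CC(=O)N(C)OC | starting material
3 | [(3S)-3,7-dimethyloct-6-en-1-yl]magnesium bromide | Br[Mg]CC[C@@H](C)CCC=C(C)C | intermediate
4 | (S)-5,9-dimethyldec-8-en-2-one | CC(=O)CC[C@@H](C)CCC=C(C)C | intermediate
5 | methacrolein | CC(=C)C=O | starting material
6 | (2E,6S)-2,6-dimethyl-9-oxodec-2-enal | CC(=O)CC[C@@H](C)CC/C=C(\C)C=O | intermediate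
7 | 2-[(1R,2S,4S)-2-acetyl-4-methylcyclohexyl]propanal (epimers at the propanal C2) | O=CC(C)[C@H]1CC[C@H](C)C[C@@H]1C(C)=O | intermediate
8 | (4aR,7S,8aS)-4,7-dimethyl-4a,5,6,7,8,8a-hexahydronaphthalen-1(4H)-one (C4 epimers) | O=C1C=CC(C)[C@H]2CC[C@H](C)C[C@H]12 | intermediate
9 | (4aR,7S,8aS)-2-iodo-4,7-dimethyl-4a,5,6,7,8,8a-hexahydronaphthalen-1(4H)-one (C4 epimers) | O=C1C(I)=CC(C)[C@H]2CC[C@H](C)C[C@H]12 | intermediate
10 | (4aR,7S,8aS)-N-methoxy-N,4,7-trimethyl-1-oxo-1,4,4a,5,6,7,8,8a-octahydronaphthalene-2-carboxamide (C4 epimers) | O=C1C(C(=O)N(C)OC)=CC(C)[C@H]2CC[C@H](C)C[C@H]12 | intermediate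
11 | sodium (4aS,7S,8aS)-2-[methoxy(methyl)carbamoyl]-4,7-dimethyl-4a,5,6,7,8,8a-hexahydronaphthalen-1-olate | [Na+].[O-]C1=C(C(=O)N(C)OC)C=C(C)[C@H]2CC[C@H](C)C[C@H]12 | intermediate
12 | (4aS,7S,8aS)-2-[methoxy(methyl)carbamoyl]-4,7-dimethyl-4a,5,6,7,8,8a-hexahydronaphthalen-1-yl trifluoromethanesulfonate | O=S(=O)(OC1=C(C(=O)N(C)OC)C=C(C)[C@H]2CC[C@H](C)C[C@H]12)C(F)(F)F | intermediate
13 | (E)-prop-1-en-1-ylboronic acid | C/C=C/B(O)O | starting material
14 | (4aS,7S,8aS)-N-methoxy-N,4,7-trimethyl-1-[(E)-prop-1-en-1-yl]-4a,5,6,7,8,8a-hexahydronaphthalene-2-carboxamide | C/C=C/C1=C(C(=O)N(C)OC)C=C(C)[C@H]2CC[C@H](C)C[C@H]12 | intermediate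
15 | 4-bromophenol | Oc1ccc(Br)cc1 | starting material
16 | (4-bromophenoxy)triisopropylsilane | CC(C)[Si](Oc1ccc(Br)cc1)(C(C)C)C(C)C | intermediate
17 | [4-(triisopropylsilyloxy)phenyl]lithium | [Li]c1ccc(O[Si](C(C)C)(C(C)C)C(C)C)cc1 | intermediate
18 | lithium triisopropoxy[4-(triisopropylsilyloxy)phenyl]borate | [Li+].CC(C)O[B-](OC(C)C)(OC(C)C)c1ccc(O[Si](C(C)C)(C(C)C)C(C)C)cc1 | intermediate
19 | [4-(triisopropylsilyloxy)phenyl]boronic acid | OB(O)c1ccc(O[Si](C(C)C)(C(C)C)C(C)C)cc1 | intermediate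
20 | 5-bromo-2,4-dichloropyridine | Clc1ncc(Br)c(Cl)c1 | starting material
21 | 5-bromo-2-chloro-4-[2-(trimethylsilyl)ethoxy]pyridine | Clc1ncc(Br)c(OCC[Si](C)(C)C)c1 | intermediate
22 | 5-bromo-2,4-bis[2-(trimethylsilyl)ethoxy]pyridine | C[Si](C)(C)CCOc1ncc(Br)c(OCC[Si](C)(C)C)c1 | intermediate
23 | 2,4-bis[2-(trimethylsilyl)ethoxy]-5-[4-(triisopropylsilyloxy)phenyl]pyridine | C[Si](C)(C)CCOc1ncc(-c2ccc(O[Si](C(C)C)(C(C)C)C(C)C)cc2)c(OCC[Si](C)(C)C)c1 | intermediate
24 | 3-bromo-2,4-bis[2-(trimethylsilyl)ethoxy]-5-[4-(triisopropylsilyloxy)phenyl]pyridine | C[Si](C)(C)CCOc1ncc(-c2ccc(O[Si](C(C)C)(C(C)C)C(C)C)cc2)c(OCC[Si](C)(C)C)c1Br | intermediate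
25 | {2,4-bis[2-(trimethylsilyl)ethoxy]-5-[4-(triisopropylsilyloxy)phenyl]pyridin-3-yl}lithium | C[Si](C)(C)CCOc1ncc(-c2ccc(O[Si](C(C)C)(C(C)C)C(C)C)cc2)c(OCC[Si](C)(C)C)c1[Li] | intermediate
26 | [(4aS,7S,8aS)-4,7-dimethyl-1-[(E)-prop-1-en-1-yl]-4a,5,6,7,8,8a-hexahydronaphthalen-2-yl]{2,4-bis[2-(trimethylsilyl)ethoxy]-5-[4-(triisopropylsilyloxy)phenyl]pyridin-3-yl}methanone | C/C=C/C1=C(C(=O)c2c(OCC[Si](C)(C)C)c(-c3ccc(O[Si](C(C)C)(C(C)C)C(C)C)cc3)cnc2OCC[Si](C)(C)C)C=C(C)[C@H]2CC[C@H](C)C[C@H]12 | intermediate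
27 | ilicicolin J | C/C=C/C1=C(C(=O)c2c(O)c(-c3ccc(O)cc3)c[nH]c2=O)C=C(C)[C@H]2CC[C@H](C)C[C@H]12 | target

## Step count and risks

Total step count: 14. Longest linear sequence: 9 (steps 1–7, 13, 14). The pyridine branch (steps 8–12) joins at step 13.

**Step 3 (Michael/aldol cascade).** The risks are enamine formation on the wrong side of the methyl ketone, oligomerisation of the enal, and incomplete C4a/C7 control. The fallback makes C8a a regiodefined, doubly activated donor so that ring B closes under mild, reversible base. It sets out from 1. Displacement with PhSO2Na (DMF, 60 °C) gives the phenyl sulfone F1. n-BuLi (THF, −78 °C) gives the α-lithio sulfone F2, which is acylated by 2 to the β-keto sulfone F3. Cross-metathesis with 5 (same catalyst as step 2) gives the sulfonyl keto enal F4. Cs2CO3 in MeCN closes ring B by a thermodynamically controlled Michael addition of the β-keto sulfone carbon to give the cyclised keto aldehyde F5. Pyrrolidinium acetate then closes ring A by aldol condensation to the 8a-sulfonyl enone F6. SmI2 (THF/MeOH, −78 °C) removes the sulfone, and protonation of the enolate followed by DBU equilibration gives the trans-fused enone 8, where the route resumes.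

**Step 13 (hindered aryllithium plus hindered Weinreb amide).** The risks are slow addition and γ-deprotonation of 14. The fallback changes the electrophile and adds a redox step. It sets out from 14. i-Bu2AlH (THF, −78 °C) reduces the Weinreb amide to the dienal F7. Pyridyllithium 25 (from 24 as in step 13) adds to the unhindered aldehyde to give the carbinol F8. MnO2 (CH2Cl2, rt) or Dess–Martin periodinane oxidises this doubly activated alcohol to 26, where the route resumes.

**Step 14 (threefold fluoride deprotection).** The risks are sluggish cleavage of the 2-(trimethylsilyl)ethyl ethers and base-induced isomerisation of the triene ketone. The fallback changes the pyridine protecting groups to benzyl ethers, removed by a Lewis acid at low temperature. It sets out from 20. BnOH/NaH (DMF, 80 °C) gives 2,4-bis(benzyloxy)-5-bromopyridine F9. Suzuki coupling with 19 gives the biaryl F10. NBS gives the 3-bromide F11. n-BuLi at −78 °C (exchange is faster than benzylic deprotonation) gives the 3-lithiopyridine F12, which is acylated by 14 to the dibenzyl ketone F13. BCl3 and pentamethylbenzene (CH2Cl2, −78 °C) remove both benzyl groups to give the silyl-protected pyridone F14. Bu4NF (1.2 equiv, THF, 0 °C) then has only the aryl silyl ether to cleave and gives 27, the end of the route.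

## Further compounds

F1 | step 3 | {[(3S)-3,7-dimethyloct-6-en-1-yl]sulfonyl}benzene | O=S(=O)(CC[C@@H](C)CCC=C(C)C)c1ccccc1
F2 | step 3 | [(3S)-3,7-dimethyl-1-(phenylsulfonyl)oct-6-en-1-yl]lithium | [Li]C(C[C@@H](C)CCC=C(C)C)S(=O)(=O)c1ccccc1
F3 | step 3 | (5S)-5,9-dimethyl-3-(phenylsulfonyl)dec-8-en-2-one (C3 epimers) | CC(=O)C(C[C@@H](C)CCC=C(C)C)S(=O)(=O)c1ccccc1
F4 | step 3 | (2E,6S)-2,6-dimethyl-9-oxo-8-(phenylsulfonyl)dec-2-enal | CC(=O)C(C[C@@H](C)CC/C=C(\C)C=O)S(=O)(=O)c1ccccc1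
F5 | step 3 | 2-[(1R,4S)-2-acetyl-4-methyl-2-(phenylsulfonyl)cyclohexyl]propanal | O=CC(C)[C@H]1CC[C@H](C)CC1(C(C)=O)S(=O)(=O)c1ccccc1
F6 | step 3 | (4aR,7S)-4,7-dimethyl-8a-(phenylsulfonyl)-4a,5,6,7,8,8a-hexahydronaphthalen-1(4H)-one | O=C1C=CC(C)[C@H]2CC[C@H](C)CC12S(=O)(=O)c1ccccc1
F7 | step 13 | (4aS,7S,8aS)-4,7-dimethyl-1-[(E)-prop-1-en-1-yl]-4a,5,6,7,8,8a-hexahydronaphthalene-2-carbaldehyde | C/C=C/C1=C(C=O)C=C(C)[C@H]2CC[C@H](C)C[C@H]12
F8 | step 13 | [(4aS,7S,8aS)-4,7-dimethyl-1-[(E)-prop-1-en-1-yl]-4a,5,6,7,8,8a-hexahydronaphthalen-2-yl]{2,4-bis[2-(trimethylsilyl)ethoxy]-5-[4-(triisopropylsilyloxy)phenyl]pyridin-3-yl}methanol (carbinol epimers) | C/C=C/C1=C(C(O)c2c(OCC[Si](C)(C)C)c(-c3ccc(O[Si](C(C)C)(C(C)C)C(C)C)cc3)cnc2OCC[Si](C)(C)C)C=C(C)[C@H]2CC[C@H](C)C[C@H]12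
F9 | step 14 | 2,4-bis(benzyloxy)-5-bromopyridine | Brc1cnc(OCc2ccccc2)cc1OCc1ccccc1
F10 | step 14 | 2,4-bis(benzyloxy)-5-[4-(triisopropylsilyloxy)phenyl]pyridine | CC(C)[Si](Oc1ccc(cc1)-c1cnc(OCc2ccccc2)cc1OCc1ccccc1)(C(C)C)C(C)C
F11 | step 14 | 2,4-bis(benzyloxy)-3-bromo-5-[4-(triisopropylsilyloxy)phenyl]pyridine | CC(C)[Si](Oc1ccc(cc1)-c1cnc(OCc2ccccc2)c(Br)c1OCc1ccccc1)(C(C)C)C(C)C
F12 | step 14 | {2,4-bis(benzyloxy)-5-[4-(triisopropylsilyloxy)phenyl]pyridin-3-yl}lithium | CC(C)[Si](Oc1ccc(cc1)-c1cnc(OCc2ccccc2)c([Li])c1OCc1ccccc1)(C(C)C)C(C)C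
F13 | step 14 | [(4aS,7S,8aS)-4,7-dimethyl-1-[(E)-prop-1-en-1-yl]-4a,5,6,7,8,8a-hexahydronaphthalen-2-yl]{2,4-bis(benzyloxy)-5-[4-(triisopropylsilyloxy)phenyl]pyridin-3-yl}methanone | C/C=C/C1=C(C(=O)c2c(OCc3ccccc3)c(-c3ccc(O[Si](C(C)C)(C(C)C)C(C)C)cc3)cnc2OCc2ccccc2)C=C(C)[C@H]2CC[C@H](C)C[C@H]12
F14 | step 14 | 3-{[(4aS,7S,8aS)-4,7-dimethyl-1-[(E)-prop-1-en-1-yl]-4a,5,6,7,8,8a-hexahydronaphthalen-2-yl]carbonyl}-4-hydroxy-5-[4-(triisopropylsilyloxy)phenyl]pyridin-2(1H)-one | C/C=C/C1=C(C(=O)c2c(O)c(-c3ccc(O[Si](C(C)C)(C(C)C)C(C)C)cc3)c[nH]c2=O)C=C(C)[C@H]2CC[C@H](C)C[C@H]12
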